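## The problem

Sophoraflavanone A (26) is a flavanone: a phloroglucinol-type ring A is fused through C4a–C8a to the dihydropyranone ring C, ring B (4-hydroxyphenyl) sits on C2 and a geranyl chain on C8 (flavanone numbering: O1, C2, C3, C4, C4a, C5 to C8, C8a). The only stereocentre, C2 (S), has no neighbour that could induce it, so its configuration must come from a reagent or catalyst. It is also fragile: base opens ring C by retro-oxa-Michael reaction to an achiral chalcone, and strong acid can ionise the C2–O1 bond next to the electron-rich ring B. The geranyl chain has two trisubstituted alkenes, which rules out hydrogenolysis, electrophilic halogen and strong acids (O7 adds to the proximal alkene under acid). The 8-geranyl and 6-geranyl isomers differ only in which oxygen ortho to the acyl group closes ring C, so O1 must be distinguished from O5 before the ring forms. The three phenols need a mask that tolerates organolithium reagents and fluoride and leaves under conditions gentle to C2 and the chain. The enabling feature is that the adjacent carbons C4a and C8a carry the acyl carbon C4 and the ether oxygen O1, the ortho acyl/oxy pair that an aryne delivers on inserting into the C–O bond of a carboxylic acid; the oxygen on C5 beside C4a polarises the aryne so that oxygen goes to C8a.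

## Retrosynthesis

**26 from 25.** Only the three acetal C–O bonds of the methoxymethyl (MOM) ethers are cut, so the last step touches neither C2 nor the chain. MOM is preferred over benzyl (hydrogenolysis would reduce the chain), methyl (needs strong Lewis acid) and aryl silyl ethers (lost to fluoride in the key step). It also survives butyllithium, directs it, and is inert to CsF and to Mitsunobu reagents. The forward step must use acid mild enough for the geranyl group and for C2.

**25 from 24, and 24 from 23.** The O1–C2 bond is cut. Cutting C2–C3 or running the oxa-Michael sense would pass through an achiral chalcone and require asymmetric catalysis on a hindered substrate. Cutting C2–aryl would require a chromone. Opening O1–C2 instead gives the acyclic β-hydroxy ketone 24, whose (R) carbinol is the product of a ketone reduction and is closed with inversion. O1 is the only free phenol in 24, which fixes the 8-geranyl regiochemistry. Compound 24 comes from its silyl ether 23. The forward closure must be a clean SN2 displacement, faster than ionisation or elimination at the benzylic carbon.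

**23 from 15 and 21 (key disconnection).** O1–C8a and C4–C4a are cut together, leaving an aryne from ortho-silylaryl triflate 15 and the chiral acid 21. A Friedel–Crafts or Fries acylation would need Lewis acid near the chain and would not distinguish the ring oxygens. Acylating an aryllithium would leave O1 protected like O5. The aryne cut divides the target into two fragments of similar size and brings O1 in from the acid as the only free phenol. The forward reaction must be regioselective (oxygen to C8a), must favour acyl shift over protonation of the aryl anion, and must spare the silyl ether and the carbinol centre.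

**15 from 13, 7, 3, 2 and 1, with 8.** The O–S bond of the triflate, the C8–geranyl bond, the C4a–Si bond, the carbamate and two MOM ethers are cut in turn. One O-carbamate on the symmetric phenol 2 directs metalation to both flanking positions and later becomes the triflate. Silicon goes in before the chain, so the benzylic-allylic CH2 of the geranyl group never meets an alkyllithium. For each metalation the carbamate N–H is masked in the flask by a silyl group. Trimethylsilyl serves for the first, which is quenched cold. The sturdier triethylsilyl serves for the second, which must last through copper transmetalation and warming and still leave on near-neutral methanolysis, so that no acid meets the very electron-rich arylsilane. Electrophilic geranylation or halogenation would not discriminate the ring positions and would endanger the alkenes. The sequence ends at phloroglucinol 1 and geranyl bromide 8. It requires the carbamate to outrank the pair of MOM ethers as director, and the allylation to occur at the primary carbon.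

**21 from 20, 19, 18, 17 and 16.** The carbinol C–H bond (reduction) and the bond between the methylene and the carboxyl carbon (Claisen condensation) are cut. A catalytic asymmetric transfer hydrogenation of β-keto ester 18 is preferred over an auxiliary-based acetate aldol, whose facial control is less secure for unsubstituted enolates. The catalyst is commercial and its sense is predictable. The sequence ends at 4'-hydroxyacetophenone 16 and requires high enantioselectivity on an electron-rich aryl ketone.

## Roads not taken

Alternative 1: Ring A is built last by cutting C4a–C5 and C8–C8a. The bis(silyloxy) diene A3, carrying geranyl and methoxy on one terminus, would add across the nitro-activated alkene of the chiral dihydropyranone A2. Loss of nitrous acid and methanol would then aromatise ring A and give A1.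

- Merits: C2 is set early by a catalytic hetero-Diels–Alder entry to A2 and is never activated afterwards. The 8-geranyl pattern is fixed by construction. A1 arrives with O5 and O7 free, so one MOM ether remains to be removed, against three steps after the key step in the chosen plan.
- Weak points: the reacting terminus of A3 is fully substituted and must bond to a tertiary carbon of A2. A3 is hydrolytically labile and hard to make with defined geometry. A2 requires nitration beside an ionisable benzylic ether, and its C2–O1 bond can open under the conditions of cycloaddition and double elimination, which would erode C2.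
- Comparison: this road has the better endgame and avoids the SN1 risk of the Mitsunobu closure. Against that, the chosen plan uses a documented reaction class on fragments made by routine chemistry, with regiochemistry resting on a well-understood aryne polarisation.

Alternative 2: C4a–C4, C4–C3 and O1–C2 are cut. Iodophenol A5, arylacetylene A6 and a one-carbon carbonyl unit would combine under palladium-catalysed carbonylative coupling, and the phenol would then close 6-endo onto the activated alkyne to give flavone A4.

- Merits: three components in one flask, robust and functional-group-tolerant palladium chemistry, and a base-stable product. In convergence and reliability of the C–C bond formation this road is at least equal to an aryne insertion in hot THF, and probably better.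
- Weak points: A4 has an sp2 C2, so the only stereocentre would still have to be made by enantioselective 1,4-reduction of the chromone ring. That is poorly served by known methods and competes with reduction of the chain alkenes. 5-exo closure onto the alkyne also competes, and A5 is a hexasubstituted arene.
- Comparison: the chosen plan brings C2 in as a pre-formed carbinol of defined configuration and never has to reduce beside the geranyl group.

Alternative 3: C2–C3 is cut. A chiral dirhodium tetracarboxylate such as Rh2(PTTL)4 (divalent rhodium), used as the enantiomer that gives the (2S) product, would decompose diazoketone A8, and the carbene would insert into a benzylic C–H bond of the ortho benzyl ether to give A7.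

- Merits: ring C and C2 are made in one catalytic step with no pre-formed stereocentre and no Mitsunobu reaction. The all-silyl protection allows a fluoride endgame with no acid near the chain, which is better than the acidic MOM removal of the chosen plan.
- Weak points: an acceptor-only carbene is unselective. The ether oxygen can form a five-membered oxonium ylide and undergo Stevens shift. Six-membered C–H insertion is less favoured than five-membered. The chain alkenes are open to cyclopropanation and allylic insertion, and enantiocontrol for this ring size is unproven.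
- Comparison: the chosen plan sets C2 by a ketone reduction with a predictable sense, and its key step has fewer competing pathways.

Key step: step 11

## Route

Remark on the chemistry: geranyl bromide 8 is taken as the pure (2E) isomer of commerce, and the sense of hydride delivery in step 8 is assigned by analogy with the acetophenone model of the ruthenium–diamine catalyst.

Step 1
Reactants: 1 phloroglucinol
Product: 2 3,5-bis(methoxymethoxy)phenol
Conditions: MOMCl (2.0 equiv), iPr2NEt, DMF, 0 °C → rt
Reagents that add atoms: chloromethyl methyl ether (MOMCl), COCCl
Why: Base-mediated O-alkylation of a phenol with an α-chloro ether; the protection is statistical, so the bis-ether is separated by chromatography from mono- and tris-ether and the mono-ether is resubmitted.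

Step 2
Reactants: 2 3,5-bis(methoxymethoxy)phenol
Product: 3 3,5-bis(methoxymethoxy)phenyl N-isopropylcarbamate
Conditions: iPrNCO, Et3N (cat.), CH2Cl2, rt
Reagents that add atoms: isopropyl isocyanate, CC(C)N=C=O
Why: Amine-catalysed addition of the phenol to an isocyanate (carbamoylation); the N-monosubstituted carbamate is chosen because it can later be removed by mild E1cB cleavage.

Step 3
Reactants: 3 3,5-bis(methoxymethoxy)phenyl N-isopropylcarbamate
Product: 7 3,5-bis(methoxymethoxy)-2-(trimethylsilyl)phenyl N-isopropylcarbamate, via N-silyl carbamate 4 (not isolated), via aryllithium 5 (not isolated), via N-silyl C-silyl carbamate 6 (not isolated)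
Conditions: TMSOTf, TMEDA, Et2O, 0 °C → rt; n-BuLi (2.2 equiv), TMEDA, −78 °C; TMSCl, −78 °C → rt; MeOH, aq. NH4Cl
Reagents that add atoms: chlorotrimethylsilane, C[Si](C)(C)Cl
Why: Directed ortho-metalation of an aryl carbamate after in situ N-silylation; the carbamate is a stronger director than a MOM ether, so lithiation should occur between carbamate and MOM rather than between the two MOM ethers, and the two such sites are equivalent. TMSOTf is used pre-complexed with the diamine so that it silylates nitrogen and does not activate the acetals, and the diamine hydrotriflate so formed takes up the first equivalent of n-BuLi. The N–Si bond is cleaved by methanol on work-up, while the C–Si bond stays.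

Step 4
Reactants: 7 3,5-bis(methoxymethoxy)-2-(trimethylsilyl)phenyl N-isopropylcarbamate, 8 geranyl bromide
Product: 13 2-geranyl-3,5-bis(methoxymethoxy)-6-(trimethylsilyl)phenyl N-isopropylcarbamate, via N-triethylsilyl carbamate 9 (not isolated), via aryllithium 10 (not isolated), via arylcopper 11 (not isolated), via N-triethylsilyl geranyl carbamate 12 (not isolated)
Conditions: TESOTf, TMEDA, Et2O, 0 °C → rt; n-BuLi (2.1 equiv), TMEDA, −78 °C; CuBr·SMe2 (1.2 equiv), THF, −78 → −40 °C; 8, −78 → 0 °C; MeOH, aq. NH4Cl, rt
Reagents that add atoms: none
Why: The N–H is masked in the flask as the N-triethylsilyl carbamate, sturdier than its trimethylsilyl analogue so that it should last through transmetalation and warming, and a second carbamate-directed ortho-metalation then takes the remaining position between carbamate and MOM. Transmetalation to monovalent copper and allylation of the arylcopper at the primary carbon of the allylic bromide (SN2) keep the (E) alkene, and the chain is introduced only after the last alkyllithium has been consumed. The N–Si bond is cleaved by near-neutral methanolysis on work-up, so no acid meets the MOM ethers or the electron-rich arylsilane.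

Step 5
Reactants: 13 2-geranyl-3,5-bis(methoxymethoxy)-6-(trimethylsilyl)phenyl N-isopropylcarbamate
Product: 15 2-geranyl-3,5-bis(methoxymethoxy)-6-(trimethylsilyl)phenyl trifluoromethanesulfonate, via phenol 14 (not isolated)
Conditions: Et2NH, DBU, MeCN, 40 °C; then PhNTf2, 40 °C
Reagents that add atoms: N-phenylbis(trifluoromethanesulfonimide), O=S(=O)(N(c1ccccc1)S(=O)(=O)C(F)(F)F)C(F)(F)F
Why: E1cB cleavage of the N–H carbamate (the isocyanate is trapped by Et2NH as a urea) releases the hindered phenoxide, which is triflated in the same flask; this one-pot carbamate-to-triflate conversion is a standard entry to ortho-silylaryl triflates.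

Step 6
Reactants: 16 4'-hydroxyacetophenone
Product: 17 4'-(methoxymethoxy)acetophenone
Conditions: MOMCl, iPr2NEt, CH2Cl2, 0 °C → rt
Reagents that add atoms: chloromethyl methyl ether (MOMCl), COCCl
Why: Routine O-alkylation of a phenol; the same acetal is used on all three phenols so that one final step removes them together.

Step 7
Reactants: 17 4'-(methoxymethoxy)acetophenone
Product: 18 ethyl 3-[4-(methoxymethoxy)phenyl]-3-oxopropanoate
Conditions: NaH, (EtO)2CO, THF, reflux; then AcOH
Reagents that add atoms: diethyl carbonate, CCOC(=O)OCC
Why: Crossed Claisen condensation of the ketone enolate with a carbonate ester, driven by deprotonation of the β-keto ester formed.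

Step 8
Reactants: 18 ethyl 3-[4-(methoxymethoxy)phenyl]-3-oxopropanoate
Product: 19 ethyl (3R)-3-hydroxy-3-[4-(methoxymethoxy)phenyl]propanoate
Conditions: RuCl[(R,R)-TsDPEN](p-cymene) (1 mol %), HCO2H/Et3N (5:2), EtOAc, 30 °C
Reagents that add atoms: none
Why: Noyori asymmetric transfer hydrogenation; the hydride of divalent ruthenium is delivered through the six-membered outer-sphere transition state with the aryl ring held against the cymene ligand, which by the acetophenone model should give the (R) carbinol from the (R,R) catalyst. The ester arm takes the place of methyl without changing the priority order.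

Step 9
Reactants: 19 ethyl (3R)-3-hydroxy-3-[4-(methoxymethoxy)phenyl]propanoate
Product: 20 ethyl (3R)-3-(tert-butyldimethylsilyloxy)-3-[4-(methoxymethoxy)phenyl]propanoate
Conditions: TBSCl, imidazole, DMF, rt
Reagents that add atoms: tert-butyldimethylsilyl chloride, CC(C)(C)[Si](C)(C)Cl
Why: Standard imidazole-promoted silylation of a secondary alcohol; the ether keeps the alkoxide from adding to the aryne or triggering retro-aldol cleavage later.

Step 10
Reactants: 20 ethyl (3R)-3-(tert-butyldimethylsilyloxy)-3-[4-(methoxymethoxy)phenyl]propanoate
Product: 21 (3R)-3-(tert-butyldimethylsilyloxy)-3-[4-(methoxymethoxy)phenyl]propanoic acid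
Conditions: LiOH, THF/MeOH/H2O, 0 °C → rt; then 1 M HCl to pH 4, 0 °C
Reagents that add atoms: lithium hydroxide, [Li+].[OH-]
Why: Ester saponification at low temperature, where the poor silanolate leaving group should not be expelled by E1cB; cold acidification to pH 4 spares acetal and silyl ether.

Step 11
Reactants: 15 2-geranyl-3,5-bis(methoxymethoxy)-6-(trimethylsilyl)phenyl trifluoromethanesulfonate, 21 (3R)-3-(tert-butyldimethylsilyloxy)-3-[4-(methoxymethoxy)phenyl]propanoic acid
Product: 23 (3R)-3-(tert-butyldimethylsilyloxy)-1-[3-geranyl-2-hydroxy-4,6-bis(methoxymethoxy)phenyl]-3-[4-(methoxymethoxy)phenyl]propan-1-one, via aryne 22 (not isolated)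
Conditions: CsF (4 equiv), THF, sealed tube, 100 °C
Reagents that add atoms: none
Why: Fluoride attacks silicon in 15 and triflate leaves, giving aryne 22 (C4a≡C8a), while the acid is present as its cesium carboxylate. The carboxylate oxygen should add at C8a, the aryne carbon meta to the C5 acetal oxygen, because that σ-withdrawing oxygen distorts the aryne and stabilises the carbanion developing at C4a; attack at C4a would also meet lone-pair repulsion from O5, and this bias should outweigh the modest bulk of the C8 geranyl group. The C4a aryl anion then attacks the adjacent ester carbonyl through a four-membered transition state (a transient 4-exo-trig closure that reopens), moving the acyl group from oxygen to carbon; this forms O1–C8a and C4–C4a and closes no ring of the product. The closest known reaction type is the CsF-promoted insertion of arynes from ortho-silylaryl triflates into the C–O bond of carboxylic acids in hot THF, which gives ortho-hydroxyaryl ketones. No stereocentre is created, and the (R) carbinol lies two atoms from the reacting carbonyl and is carried through. Acyl shift must beat protonation of the aryl anion, which THF (no acidic C–H) and excess CsF favour; the new phenol O1 is chelated to the ketone and flanked by the chain, which should curb a second arylation. The temperature is held at the low end of the known window to limit fluoride attack on the silyl ether and E1cB loss of silanolate; anything that does eliminate and cyclise is removed by chromatography here, so it cannot lower the enantiomeric purity later.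

Step 12
Reactants: 23 (3R)-3-(tert-butyldimethylsilyloxy)-1-[3-geranyl-2-hydroxy-4,6-bis(methoxymethoxy)phenyl]-3-[4-(methoxymethoxy)phenyl]propan-1-one
Product: 24 (3R)-1-[3-geranyl-2-hydroxy-4,6-bis(methoxymethoxy)phenyl]-3-hydroxy-3-[4-(methoxymethoxy)phenyl]propan-1-one
Conditions: TBAF, AcOH (1:1), THF, 0 °C → rt
Reagents that add atoms: none
Why: Fluoride-mediated Si–O cleavage; buffering with acetic acid should keep the β-hydroxy ketone from retro-aldol cleavage or dehydration, and the acetals and alkenes are inert.

Step 13
Reactants: 24 (3R)-1-[3-geranyl-2-hydroxy-4,6-bis(methoxymethoxy)phenyl]-3-hydroxy-3-[4-(methoxymethoxy)phenyl]propan-1-one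
Product: 25 (2S)-8-geranyl-5,7-bis(methoxymethoxy)-2-[4-(methoxymethoxy)phenyl]chroman-4-one
Conditions: PPh3, DIAD, THF, 0 °C
Reagents that add atoms: none
Why: Intramolecular Mitsunobu etherification, known for closing 2'-hydroxy-β-hydroxy ketones to 2-substituted chroman-4-ones; O1, the only free phenol, displaces the oxyphosphonium group at C2 in a 6-exo-tet SN2 closure with inversion, so the (R) carbinol becomes the (2S) ether. Low temperature is used to favour concerted displacement over ionisation of the electron-rich benzylic centre.

Step 14
Reactants: 25 (2S)-8-geranyl-5,7-bis(methoxymethoxy)-2-[4-(methoxymethoxy)phenyl]chroman-4-one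
Product: 26 sophoraflavanone A, (2S)-8-geranyl-5,7-dihydroxy-2-(4-hydroxyphenyl)chroman-4-one
Conditions: 3 M aq. HCl, MeOH, 45 °C
Reagents that add atoms: none
Why: Acid-catalysed transacetalisation of the three MOM ethers to methanol, a standard unmasking for prenylated flavonoids; dilute acid at moderate temperature should leave the alkenes and the closed ring C, and hence C2, untouched.

## Compound list

1 | phloroglucinol | Oc1cc(O)cc(O)c1 | starting material
2 | 3,5-bis(methoxymethoxy)phenol | COCOc1cc(O)cc(OCOC)c1 | intermediate
3 | 3,5-bis(methoxymethoxy)phenyl N-isopropylcarbamate | CC(C)NC(=O)Oc1cc(OCOC)cc(OCOC)c1 | intermediate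
4 | 3,5-bis(methoxymethoxy)phenyl N-isopropyl-N-(trimethylsilyl)carbamate | CC(C)N([Si](C)(C)C)C(=O)Oc1cc(OCOC)cc(OCOC)c1 | intermediate
5 | 2-lithio derivative of 4 | CC(C)N([Si](C)(C)C)C(=O)Oc1cc(OCOC)cc(OCOC)c1[Li] | intermediate
6 | 3,5-bis(methoxymethoxy)-2-(trimethylsilyl)phenyl N-isopropyl-N-(trimethylsilyl)carbamate | CC(C)N([Si](C)(C)C)C(=O)Oc1cc(OCOC)cc(OCOC)c1[Si](C)(C)C | intermediate
7 | 3,5-bis(methoxymethoxy)-2-(trimethylsilyl)phenyl N-isopropylcarbamate | CC(C)NC(=O)Oc1cc(OCOC)cc(OCOC)c1[Si](C)(C)C | intermediate
8 | geranyl bromide, (2E)-1-bromo-3,7-dimethylocta-2,6-diene | CC(C)=CCC/C(C)=C/CBr | starting material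
9 | 3,5-bis(methoxymethoxy)-2-(trimethylsilyl)phenyl N-isopropyl-N-(triethylsilyl)carbamate | CC[Si](CC)(CC)N(C(C)C)C(=O)Oc1cc(OCOC)cc(OCOC)c1[Si](C)(C)C | intermediate
10 | 6-lithio derivative of 9 | CC[Si](CC)(CC)N(C(C)C)C(=O)Oc1c([Li])c(OCOC)cc(OCOC)c1[Si](C)(C)C | intermediate
11 | arylcopper from 10 | CC[Si](CC)(CC)N(C(C)C)C(=O)Oc1c([Cu])c(OCOC)cc(OCOC)c1[Si](C)(C)C | intermediate
12 | 2-geranyl-3,5-bis(methoxymethoxy)-6-(trimethylsilyl)phenyl N-isopropyl-N-(triethylsilyl)carbamate | CC(C)=CCC/C(C)=C/Cc1c(OCOC)cc(OCOC)c([Si](C)(C)C)c1OC(=O)N(C(C)C)[Si](CC)(CC)CC | intermediate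
13 | 2-geranyl-3,5-bis(methoxymethoxy)-6-(trimethylsilyl)phenyl N-isopropylcarbamate | CC(C)=CCC/C(C)=C/Cc1c(OCOC)cc(OCOC)c([Si](C)(C)C)c1OC(=O)NC(C)C | intermediate
14 | 2-geranyl-3,5-bis(methoxymethoxy)-6-(trimethylsilyl)phenol (formed as its DBU-H salt) | CC(C)=CCC/C(C)=C/Cc1c(OCOC)cc(OCOC)c([Si](C)(C)C)c1O | intermediate
15 | 2-geranyl-3,5-bis(methoxymethoxy)-6-(trimethylsilyl)phenyl trifluoromethanesulfonate | CC(C)=CCC/C(C)=C/Cc1c(OCOC)cc(OCOC)c([Si](C)(C)C)c1OS(=O)(=O)C(F)(F)F | intermediate
16 | 4'-hydroxyacetophenone | CC(=O)c1ccc(O)cc1 | starting material
17 | 4'-(methoxymethoxy)acetophenone | CC(=O)c1ccc(OCOC)cc1 | intermediate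
18 | ethyl 3-[4-(methoxymethoxy)phenyl]-3-oxopropanoate | CCOC(=O)CC(=O)c1ccc(OCOC)cc1 | intermediate
19 | ethyl (3R)-3-hydroxy-3-[4-(methoxymethoxy)phenyl]propanoate | CCOC(=O)C[C@@H](O)c1ccc(OCOC)cc1 | intermediate
20 | ethyl (3R)-3-(tert-butyldimethylsilyloxy)-3-[4-(methoxymethoxy)phenyl]propanoate | CCOC(=O)C[C@@H](O[Si](C)(C)C(C)(C)C)c1ccc(OCOC)cc1 | intermediate
21 | (3R)-3-(tert-butyldimethylsilyloxy)-3-[4-(methoxymethoxy)phenyl]propanoic acid | CC(C)(C)[Si](C)(C)O[C@@H](c1ccc(OCOC)cc1)CC(=O)O | intermediate
22 | 3-geranyl-4,6-bis(methoxymethoxy)benzyne (1,2-didehydrobenzene) | CC(C)=CCC/C(C)=C/CC1=C(OCOC)C=C(OCOC)C#C1 | intermediate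
23 | (3R)-3-(tert-butyldimethylsilyloxy)-1-[3-geranyl-2-hydroxy-4,6-bis(methoxymethoxy)phenyl]-3-[4-(methoxymethoxy)phenyl]propan-1-one | CC(C)=CCC/C(C)=C/Cc1c(OCOC)cc(OCOC)c(C(=O)C[C@@H](O[Si](C)(C)C(C)(C)C)c2ccc(OCOC)cc2)c1O | intermediate
24 | (3R)-1-[3-geranyl-2-hydroxy-4,6-bis(methoxymethoxy)phenyl]-3-hydroxy-3-[4-(methoxymethoxy)phenyl]propan-1-one | CC(C)=CCC/C(C)=C/Cc1c(OCOC)cc(OCOC)c(C(=O)C[C@@H](O)c2ccc(OCOC)cc2)c1O | intermediate
25 | (2S)-8-geranyl-5,7-bis(methoxymethoxy)-2-[4-(methoxymethoxy)phenyl]chroman-4-one | CC(C)=CCC/C(C)=C/Cc1c(OCOC)cc(OCOC)c2c1O[C@H](c1ccc(OCOC)cc1)CC2=O | intermediate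
26 | sophoraflavanone A, (2S)-8-geranyl-5,7-dihydroxy-2-(4-hydroxyphenyl)chroman-4-one | CC(C)=CCC/C(C)=C/Cc1c(O)cc(O)c2c1O[C@H](c1ccc(O)cc1)CC2=O | target

## Step count and least certain steps

Total step count: 14. Longest linear sequence: 9 steps (steps 1–5, then 11–14; the acid branch, steps 6–10 followed by 11–14, is equally long).

**Step 11 (key step).**
- Risk: the aryl anion may be protonated, or may take a proton from the ester α-methylene (followed by β-elimination), before the acyl shift occurs.
- Risk: hot fluoride may cleave the silyl ether, which leads to retro-aldol cleavage, or the product may lose silanolate by E1cB.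
- Risk: the geranyl group may erode the regioselectivity of carboxylate addition.
- Fallback: the same two bonds are made stepwise by directed metalation, setting out from 3 and returning at 23. Carbamate 3 is N-silylated and lithiated as in step 3, transmetalated to copper and allylated with 8 to give 2-geranyl-3,5-bis(methoxymethoxy)phenyl N-isopropylcarbamate F1. Acid 21 is coupled with N,O-dimethylhydroxylamine to give (3R)-3-(tert-butyldimethylsilyloxy)-N-methoxy-3-[4-(methoxymethoxy)phenyl]-N-methylpropanamide F2. A second carbamate-directed lithiation of F1 at the remaining ortho position (again after in situ N-silylation, at −78 °C so that ring lithiation outpaces deprotonation of the benzylic-allylic CH2) and acylation with F2 gives 2-[(3R)-3-(tert-butyldimethylsilyloxy)-3-[4-(methoxymethoxy)phenyl]propanoyl]-6-geranyl-3,5-bis(methoxymethoxy)phenyl N-isopropylcarbamate F3. Cleavage with Et2NH and DBU, run at the lowest temperature that works so that the base does not expel silanolate, frees O1 and gives 23.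

**Step 13.**
- Risk: the oxyphosphonium intermediate on the para-alkoxybenzylic carbon may ionise, causing partial racemisation.
- Risk: E1cB elimination toward the enone may compete with displacement.
- Fallback: C2 is set by kinetic resolution instead of invertive substitution, setting out from 23 and returning at 25. DBU expels silanolate from 23 to give (E)-1-[3-geranyl-2-hydroxy-4,6-bis(methoxymethoxy)phenyl]-3-[4-(methoxymethoxy)phenyl]prop-2-en-1-one F4. NaOAc in refluxing EtOH closes it to racemic 8-geranyl-5,7-bis(methoxymethoxy)-2-[4-(methoxymethoxy)phenyl]chroman-4-one F5. Transfer hydrogenation with RuCl[(R,R)-TsDPEN](p-cymene) and HCO2H/Et3N should reduce the (2R) ketone faster, to (2R,4R)-8-geranyl-5,7-bis(methoxymethoxy)-2-[4-(methoxymethoxy)phenyl]chroman-4-ol F6, and leave 25. At most half of the material is recovered. The same resolution can upgrade a partly racemised batch of 25.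

**Step 4.**
- Risk: lithiation beside the silyl-flanked carbamate may be incomplete, or may stray to the position between the two MOM ethers.
- Risk: the N-silyl group may be lost during transmetalation or warming, after which the carbamate anion fragments to isocyanate and phenoxide.
- Risk: the allylic bromide may be attacked at its tertiary end.
- Fallback: the chain is attached by phenoxide C-alkylation, setting out from 7 and returning at 14. Et2NH and DBU convert 7 into 3,5-bis(methoxymethoxy)-2-(trimethylsilyl)phenol F7. Its sodium salt (NaH, toluene) is C-allylated at the free ortho position with 8 to give 14, which is triflated with PhNTf2 to 15.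

**Step 14.**
- Risk: acid may promote addition of O7 to the proximal alkene or cation–olefin cyclisation of the chain.
- Risk: acid may ionise C2–O1 once the 4'-phenol is free.
- Fallback: 25 is converted to 26 by Lewis-acid-assisted thiolysis under aprotic conditions (ZnBr2, n-PrSH, CH2Cl2, 0 °C), which transfers the methoxymethyl groups to sulfur without a free Brønsted acid. This fallback makes no new compound (F0).

## Further compounds

F1 | step 11 | 2-geranyl-3,5-bis(methoxymethoxy)phenyl N-isopropylcarbamate | CC(C)=CCC/C(C)=C/Cc1c(OCOC)cc(OCOC)cc1OC(=O)NC(C)C
F2 | step 11 | (3R)-3-(tert-butyldimethylsilyloxy)-N-methoxy-3-[4-(methoxymethoxy)phenyl]-N-methylpropanamide | CON(C)C(=O)C[C@@H](O[Si](C)(C)C(C)(C)C)c1ccc(OCOC)cc1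
F3 | step 11 | 2-[(3R)-3-(tert-butyldimethylsilyloxy)-3-[4-(methoxymethoxy)phenyl]propanoyl]-6-geranyl-3,5-bis(methoxymethoxy)phenyl N-isopropylcarbamate | CC(C)=CCC/C(C)=C/Cc1c(OCOC)cc(OCOC)c(C(=O)C[C@@H](O[Si](C)(C)C(C)(C)C)c2ccc(OCOC)cc2)c1OC(=O)NC(C)C
F4 | step 13 | (E)-1-[3-geranyl-2-hydroxy-4,6-bis(methoxymethoxy)phenyl]-3-[4-(methoxymethoxy)phenyl]prop-2-en-1-one | CC(C)=CCC/C(C)=C/Cc1c(OCOC)cc(OCOC)c(C(=O)/C=C/c2ccc(OCOC)cc2)c1O
F5 | step 13 | racemic 8-geranyl-5,7-bis(methoxymethoxy)-2-[4-(methoxymethoxy)phenyl]chroman-4-one | CC(C)=CCC/C(C)=C/Cc1c(OCOC)cc(OCOC)c2c1OC(c1ccc(OCOC)cc1)CC2=O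
F6 | step 13 | (2R,4R)-8-geranyl-5,7-bis(methoxymethoxy)-2-[4-(methoxymethoxy)phenyl]chroman-4-ol | CC(C)=CCC/C(C)=C/Cc1c(OCOC)cc(OCOC)c2c1O[C@@H](c1ccc(OCOC)cc1)C[C@H]2O
F7 | step 4 | 3,5-bis(methoxymethoxy)-2-(trimethylsilyl)phenol | COCOc1cc(O)c([Si](C)(C)C)c(OCOC)c1
F0 | step 14 | none | none
A1 | alternative 1 | (2S)-8-geranyl-5,7-dihydroxy-2-[4-(methoxymethoxy)phenyl]chroman-4-one | CC(C)=CCC/C(C)=C/Cc1c(O)cc(O)c2c1O[C@H](c1ccc(OCOC)cc1)CC2=O
A2 | alternative 1 | (2S)-2-[4-(methoxymethoxy)phenyl]-5-nitro-2,3-dihydro-4H-pyran-4-one | O=C1C[C@@H](c2ccc(OCOC)cc2)OC=C1[N+](=O)[O-]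
A3 | alternative 1 | 1-geranyl-1-methoxy-2,4-bis(trimethylsilyloxy)buta-1,3-diene | CC(C)=CCC/C(C)=C/CC(OC)=C(O[Si](C)(C)C)C=CO[Si](C)(C)C
A4 | alternative 2 | 8-geranyl-5,7-bis(methoxymethoxy)-2-[4-(methoxymethoxy)phenyl]-4H-chromen-4-one | CC(C)=CCC/C(C)=C/Cc1c(OCOC)cc(OCOC)c2c1OC(c1ccc(OCOC)cc1)=CC2=O
A5 | alternative 2 | 2-geranyl-6-iodo-3,5-bis(methoxymethoxy)phenol | CC(C)=CCC/C(C)=C/Cc1c(OCOC)cc(OCOC)c(I)c1O
A6 | alternative 2 | 1-ethynyl-4-(methoxymethoxy)benzene | C#Cc1ccc(OCOC)cc1
A7 | alternative 3 | (2S)-5,7-bis(tert-butyldimethylsilyloxy)-2-[4-(tert-butyldimethylsilyloxy)phenyl]-8-geranylchroman-4-one | CC(C)=CCC/C(C)=C/Cc1c(O[Si](C)(C)C(C)(C)C)cc(O[Si](C)(C)C(C)(C)C)c2c1O[C@H](c1ccc(O[Si](C)(C)C(C)(C)C)cc1)CC2=O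
A8 | alternative 3 | 2-diazo-1-{4,6-bis(tert-butyldimethylsilyloxy)-2-[4-(tert-butyldimethylsilyloxy)benzyloxy]-3-geranylphenyl}ethan-1-one | CC(C)=CCC/C(C)=C/Cc1c(O[Si](C)(C)C(C)(C)C)cc(O[Si](C)(C)C(C)(C)C)c(C(=O)C=[N+]=[N-])c1OCc1ccc(O[Si](C)(C)C(C)(C)C)cc1
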